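## The problem

1. Cembrane numbering is used for every compound. C1 is the ring CH bearing the branch C15H(C17H3)–C16(=O). The ring then runs C2H2, C3H(O-lactone), C4(OH)(C18H3), C5H2, C6H=C7H, C8(OOH)(C19H3), C9H2, C10H2, C11H–C12(C20H3) (epoxide), C13H2, C14H2. The target is therefore a 14-membered carbocycle bridged from C1 to C3 by a δ-lactone (ring O–C3–C2–C1–C15–C16), a bicyclo[11.3.1] system.
2. On the lactone ring the bonds C1–C14 and C3–C4 are cis and C17 is trans to C14. All three substituents are thus equatorial, and C15, which is epimerisable, sits in its favoured position.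
3. The seven stereocentres form three islands (C15/C1/C3/C4, C8, C11/C12). Saturated CH2 pairs separate them, so no island can control another through bonds.
4. C3(O)/C4(O) is the anti-dioxygenation pattern of an E-olefin, that is a (3S,4S)-epoxide opened at C3 with inversion. The 11S,12S-epoxide and the 8S C–O bond have the same local sense.
5. The skeleton holds three nearly identical E-CH=C(CH3) units (C3/C4, C7/C8, C11/C12), and each must undergo a different oxidation. This is the central selectivity problem.
6. The carbocycle has no heteroatom link, and most ring members (C2, C5, C9, C10, C13, C14) are bare CH2 groups, so few positions offer a handle for ring closure.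
7. The tertiary allylic hydroperoxide is sensitive to reduction, to acid (Hock cleavage) and to radical allylic shift, so it must come last. The trisubstituted epoxide is acid-labile and the lactone α-centre is base-labile.
8. The enabling feature is C13. It is functionless in the target, it flanks epoxide carbon C12, and it stands 1,3 to C1 (C13–C14–C1). An ester oxygen on C13 completes the six-atom array C15=C16–O–C13–C14=C1 for a [3,3] shift. The acid released by that shift lies exactly one δ-lactone ring (O–C16–C15–C1–C2–C3) away from a 3,4-epoxide.

## Retrosynthesis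

**20 ⇒ 19 (cut C8–O, return the olefin from C6=C7 to C7=C8).**
- The hydroperoxide cannot be carried through any earlier step.
- A tertiary allylic OOH beside an E-disubstituted olefin is the retron of a Schenck ene reaction.
- Compound 19 has one olefin, so only regiochemistry (C6–H against C19–H) and face selectivity are asked of the forward step.

**19 ⇒ 18 (add unsaturation at C13=C14).**
- This costs one reduction.
- It places an olefin where a sigmatropic shift would leave it.
- The forward step must distinguish a disubstituted from a trisubstituted olefin without touching an allylic epoxide.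

**18 ⇒ 14 (cut C1–C15 and O–C3; key disconnection).**
- C1–C15 is the only bond at C1 that lies outside the carbocycle.
- Cutting it removes the whole branch, the lactone ring and the stereocentres C1 and C15. Cutting C1–C2 or C1–C14 would keep the branch and its stereochemical burden in a chain fragment.
- Written as a retro-[3,3] shift, the propanoate moves to O13 of the branch-free macrocycle 14, and the lactone oxygen is traced to a 3,4-epoxide.
- The forward reaction must transfer C13 chirality to C1, set C15, and let the freed acid 17 open the epoxide at C3 only.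

**14 ⇒ 12 + 13, then 12 ⇒ 9 (cut O13–acyl, then C13–C14).**
- C13 adjoins the fully substituted C12, so it is a poor SN2 centre but a good aldehyde.
- Closing the ring by carbonyl addition creates exactly the allylic oxygen that the key step consumes.
- Closing at C1–C2 instead would require a macrocyclic SN2 and would deliver no oxygen at C13.
- Compound 9 is an open chain. The forward step must give an E-olefin (C14=C1) and the 13S alcohol.

**9 ⇒ 8 ⇒ 7 ⇒ 6 ⇒ 5 (remove the C13 oxygen and the 11,12-epoxide).**
- C13 is the E-methyl group of a terminal isopropylidene unit, the one position that allylic hydroxylation selects in a polyprenyl chain.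
- The hydroxyl of 6 makes C11=C12 the only allylic-alcohol olefin, so a directed asymmetric epoxidation reaches it and spares C7=C8.
- The same oxygen later becomes the aldehyde, the carrier of the branch and one carboxyl oxygen.

**5 ⇒ 2 + 3, then 2 ⇒ 1 (cut C1–C2, remove the 3,4-epoxide).**
- The ring carbons C2–C13 with C18–C20 are those of 1, with all three olefins in place. C1 and C14 are the two alkyne carbons of 3.
- In 1 only C3=C4 is an allylic-alcohol olefin, so the first directed epoxidation is also site-specific.
- Both epoxidations need the same catalyst enantiomer.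
- In total, 15 + 2 + 3 carbons come from three commercial compounds (1, 3, 13).

## Roads not taken

**Alternative 1 (the obvious, biosynthesis-ordered route).**
- Cut: both epoxide oxygens and O–C3, back to the macrocyclic (3E,7E,11E)-triene acid A1. A1 would itself be closed at C1–C2 from an open C20 chain or by olefin metathesis.
- Forward key step: peripheral epoxidation of C3=C4 and C11=C12 of A1, lactonisation, then the ene reaction.
- Why the chosen plan is better:
  - A1 offers three olefins of equal substitution and electron density, and no peracid or dioxirane can be asked to leave C7=C8 alone.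
  - Facial sense would rest on a conformer population biased by C1 only.
  - C1 and C15 would still have to be built in a chain-assembly phase about as long as the whole present route.
  - In the chosen plan each epoxide is placed while its olefin is the only allylic alcohol.

**Alternative 2.**
- Cut: C3–C4.
- Forward key step: reductive ketone–aldehyde coupling (pinacol macrocyclisation) of keto aldehyde A2 with low-valent titanium or SmI2. The C3 alkoxide then closes the lactone on the C16 ester, so two rings form in one operation.
- Why the chosen plan is better:
  - C3 and C4 would both be created in the ring-closing event, with no nearby control element and four possible diols.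
  - Reductants strong enough for the coupling also deoxygenate or open the 11,12-epoxide. That epoxide would then have to come later, which restores the C7=C8/C11=C12 problem.
  - The epoxide-inversion logic of the chosen plan derives C3/C4 stereospecifically from olefin geometry.

**Alternative 3.**
- Cut: C1–C15 homolytically.
- Forward key step: 6-exo-trig attack of a C15 radical, tethered to O3, on the C1=C14 olefin of macrocyclic diol A3 (ring closed by metathesis of two allyl termini).
- It shares the idea of a branch-free ring.
- Why the chosen plan is better:
  - A3 requires a vinyl nucleophile to displace a leaving group at the neopentyl-like C13.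
  - An ester tether is held in the s-trans form and cannot reach C1.
  - An acetal tether needs protection of the C4 hydroxyl and a later oxidation of the acetal carbon beside an acid-labile epoxide.
  - The slow 6-exo closure sets C1 only by a chair preference and does not set C15 at all.
  - The [3,3] shift is concerted and stereospecific, and C13 is attacked as a carbonyl.

Key step: step 9

Assumption: 1 is used in high (2E,6E) isomeric purity, because the E geometry of C3=C4 becomes the relative configuration within the 3,4-epoxide.

## Steps

Step 1
Reactants: 1 (2E,6E)-farnesol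
Product: 2 (2S,3S)-2,3-epoxyfarnesol (3S,4S-epoxide in target numbering)
Conditions: Ti(OiPr)4 (0.1 equiv), L-(+)-diethyl tartrate (0.12 equiv), t-BuOOH, 4 Å MS, CH2Cl2, −20 °C
Reagents that add atoms: tert-butyl hydroperoxide, CC(C)(C)OO
Why: Sharpless asymmetric epoxidation reaches only C3=C4, the one olefin that is part of an allylic alcohol, so C7=C8 and C11=C12 stay intact. L-(+)-tartrate converts E-3-methyl-2-alken-1-ols into the (2S,3S)-epoxy alcohols, which sets 3S and 4S.

Step 2
Reactants: 2 (2S,3S)-2,3-epoxyfarnesol; 3 ethynyltrimethylsilane
Product: 5 (3S,4S)-epoxy dienyne bearing SiMe3 on C14, via epoxy triflate 4 (not isolated)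
Conditions: Tf2O, 2,6-lutidine, CH2Cl2, −78 °C; then LiC≡CSiMe3 (from 3 and n-BuLi), THF–DMPU, −78 → −30 °C
Reagents that add atoms: triflic anhydride, O=S(=O)(OS(=O)(=O)C(F)(F)F)C(F)(F)F (its atoms stay only in 4)
Why: SN2 alkylation of a lithium acetylide by a primary triflate proceeds far below the temperature at which an unactivated trisubstituted epoxide is opened. No stereocentre is touched, and the two alkyne carbons become C1 and C14.

Step 3
Reactants: 5 (3S,4S)-epoxy dienyne bearing SiMe3 on C14
Product: 6 (11E)-C13 allylic alcohol
Conditions: SeO2 (0.3 equiv), t-BuOOH, CH2Cl2, 0 → 25 °C, stopped at partial conversion with recovery of 5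
Reagents that add atoms: tert-butyl hydroperoxide, CC(C)(C)OO (terminal oxygen source, relayed by SeO2)
Why: Selenium dioxide allylic hydroxylation (ene reaction then [2,3] shift) prefers the terminal isopropylidene olefin and, within it, the E-methyl group. C13 is therefore oxygenated and C11=C12 acquires the E geometry.

Step 4
Reactants: 6 (11E)-C13 allylic alcohol
Product: 7 (3S,4S,11S,12S)-bis-epoxy alcohol
Conditions: Ti(OiPr)4 (0.1 equiv), L-(+)-diethyl tartrate (0.12 equiv), t-BuOOH, 4 Å MS, CH2Cl2, −20 °C
Reagents that add atoms: tert-butyl hydroperoxide, CC(C)(C)OO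
Why: In this second Sharpless asymmetric epoxidation C11=C12 is the only allylic-alcohol olefin, so C7=C8 is spared again, and the same tartrate gives the (2S,3S)-type product of E-2-methyl-2-alken-1-ols, which is 11S,12S. Any minor enantiomer carried from step 1 becomes a separable diastereomer, so the enantiomeric purity of 7 should exceed that of 2.

Step 5
Reactants: 7 (3S,4S,11S,12S)-bis-epoxy alcohol
Product: 8 bis-epoxy alcohol with terminal alkyne
Conditions: K2CO3 (0.2 equiv), MeOH, 0 °C
Reagents that add atoms: none
Why: Base-catalysed protiodesilylation of an alkynylsilane. A Payne rearrangement would require attack at the fully substituted C12 and should not compete under these mild conditions.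

Step 6
Reactants: 8 bis-epoxy alcohol with terminal alkyne
Product: 9 bis-epoxy ynal
Conditions: TEMPO (0.1 equiv), PhI(OAc)2, CH2Cl2, 25 °C
Reagents that add atoms: none
Why: Oxoammonium oxidation of a primary alcohol stops at the aldehyde. C12 carries no hydrogen, so the α-centre cannot epimerise (C12 becomes R by CIP only).

Step 7
Reactants: 9 bis-epoxy ynal
Product: 12 macrocyclic (13S)-allylic alcohol with E-C14=C1, via alkenylborane 10 (not isolated), via alkenylzinc 11 (not isolated)
Conditions: Cy2BH, hexane–CH2Cl2, 0 °C; solution added over 6 h to Et2Zn, (−)-DAIB (0.1 equiv), hexane, 0 °C (final 5 mM); H2O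
Reagents that add atoms: dicyclohexylborane, B(C1CCCCC1)C1CCCCC1 (atoms only in 10); diethylzinc, CC[Zn]CC (atoms only in 11)
Why: Syn hydroboration of the terminal alkyne (boron on C14) outruns attack on the aldehyde or on the trisubstituted olefin. Boron-to-zinc exchange and amino-alcohol-catalysed intramolecular alkenylzinc addition under slow addition then close the ring as an E-allylic alcohol, a reaction type established for ω-alkynals. (−)-DAIB directs organozinc reagents to the Si face of aldehydes, which here gives 13S, the same face that a Felkin–Anh approach anti to the epoxide C–O bond should expose.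

Step 8
Reactants: 12 macrocyclic (13S)-allylic alcohol with E-C14=C1; 13 propanoic anhydride
Product: 14 macrocyclic (13S)-allylic propanoate
Conditions: 13, Et3N, DMAP (0.2 equiv), CH2Cl2, 0 → 25 °C
Reagents that add atoms: none
Why: DMAP-catalysed acylation with retention at C13. It brings in C15, C16 and C17.

Step 9
Reactants: 14 macrocyclic (13S)-allylic propanoate
Product: 18 13,14-didehydro hydroxy lactone, via silyl ketene acetal 15 (not isolated), via silyl ester 16 (not isolated), via epoxy acid 17 (not isolated)
Conditions: LiN(iPr)2, THF, −78 °C; Me3SiCl–Et3N, −78 → 25 °C; MeOH, 0 °C; evaporation; toluene, 45 °C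
Reagents that add atoms: chlorotrimethylsilane, C[Si](C)(C)Cl (its atoms stay only in 15 and 16)
Why: Ireland–Claisen rearrangement followed in the same flask by epoxy-acid lactonisation; the closest known types are the rearrangement of E-allylic propanoates of secondary alcohols and the spontaneous δ-lactonisation of 5,6-epoxy acids. Kinetic deprotonation in THF without polar cosolvent and O-silylation give the (E)-silyl ketene acetal 15, with C17 cis to the allylic oxygen. Compound 15 reorganises through the array C15=C16–O–C13–C14=C1 in a chair whose bulky, fully substituted C12 must be pseudo-equatorial, so C1–C15 forms on the face of C14=C1 that carried O13 (13S gives the C1 configuration of the target, S by CIP in 16–18 and R in 19 and 20) and the olefin moves to C13=C14 with E geometry. An E-olefin and an (E)-ketene acetal in a chair give the anti product, that is 15S with C17 trans to C14, and any leakage through a boat affects only C15, which is epimerisable toward this same equatorial position. Methanolysis of 16 frees acid 17, whose carboxyl attacks C3 from the rear in a 6-exo-tet closure (SN2, 3S to 3R) to form the δ-lactone, with O4 staying on C4 (4S) as the tertiary alcohol. The ester must be deprotonated in preference to C2–H, which its far greater acidity secures. Opening must occur at C3 rather than C4, which the collinear attack geometry and the six- against seven-membered ring secure. The 3,4-epoxide must react in preference to the now allylic 11,12-epoxide, whose capture at C14 would need prior ionisation, and the aprotic, weakly acidic medium disfavours that.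

Step 10
Reactants: 18 13,14-didehydro hydroxy lactone
Product: 19 (7E)-hydroxy lactone with saturated C13–C14
Conditions: 2-nitrobenzenesulfonyl hydrazide (in portions), Et3N, THF, 25 °C
Reagents that add atoms: none
Why: Diimide reduction is a concerted syn transfer of H2 whose rate falls steeply with olefin substitution, so E-disubstituted C13=C14 should react before trisubstituted C7=C8. Unlike metal-surface hydrogenation, it does not cleave the allylic epoxide C–O bond.

Step 11
Reactants: 19 (7E)-hydroxy lactone with saturated C13–C14
Product: 20 target hydroperoxide (1R,3R,4S,6E,8S,11S,12S,15S)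
Conditions: O2, tetraphenylporphyrin (1 mol %), white LED, CH2Cl2, −20 °C
Reagents that add atoms: dioxygen, O=O
Why: In this Schenck ene reaction on the only olefin left, oxygen binds C8 and removes H from C6 on the same face, moving the double bond to C6=C7 with E geometry. The cis effect limits abstraction to the side bearing C6 and C19, and in the non-polar solvent the C4 hydroxyl can hydrogen-bond the developing perepoxide and favour the C6 side. Attack from the ring periphery on the conformer with C18, C19 and C20 on one side of the ring, the same local sense in which C3/C4 and C11/C12 carry their oxygens, gives 8S.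

## Compound list

1 | (2E,6E)-farnesol | CC(C)=CCC/C(C)=C/CC/C(C)=C/CO | starting material
2 | (2S,3S)-2,3-epoxyfarnesol (3S,4S in target numbering) | CC(C)=CCC/C(C)=C/CC[C@]1(C)O[C@H]1CO | intermediate
3 | ethynyltrimethylsilane | C#C[Si](C)(C)C | starting material
4 | triflate of 2 at O–C2 (3S,4S) | CC(C)=CCC/C(C)=C/CC[C@]1(C)O[C@H]1COS(=O)(=O)C(F)(F)F | intermediate
5 | open chain Me3Si–C14≡C1–C2H2–(3S,4S)-3,4-epoxide–C5–C6–(7E)-C7=C8–C9–C10–C11=C12Me2 | CC(C)=CCC/C(C)=C/CC[C@]1(C)O[C@H]1CC#C[Si](C)(C)C | intermediate
6 | 5 hydroxylated at C13, (7E,11E) | OC/C(C)=C/CC/C(C)=C/CC[C@]1(C)O[C@H]1CC#C[Si](C)(C)C | intermediate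
7 | (3S,4S,11S,12S)-3,4:11,12-bis-epoxy C13 alcohol, silyl alkyne | OC[C@]1(C)O[C@H]1CC/C(C)=C/CC[C@]2(C)O[C@H]2CC#C[Si](C)(C)C | intermediate
8 | (3S,4S,11S,12S)-bis-epoxy C13 alcohol, terminal alkyne | OC[C@]1(C)O[C@H]1CC/C(C)=C/CC[C@]2(C)O[C@H]2CC#C | intermediate
9 | bis-epoxy ynal, C13 aldehyde (3S,4S,11S; C12 unchanged in space, R by CIP) | O=C[C@]1(C)O[C@H]1CC/C(C)=C/CC[C@]2(C)O[C@H]2CC#C | intermediate
10 | (E)-C14 alkenyl(dicyclohexyl)borane of 9 | O=C[C@]1(C)O[C@H]1CC/C(C)=C/CC[C@]2(C)O[C@H]2C/C=C/B(C3CCCCC3)C3CCCCC3 | intermediate
11 | (E)-C14 alkenyl(ethyl)zinc of 9 | O=C[C@]1(C)O[C@H]1CC/C(C)=C/CC[C@]2(C)O[C@H]2C/C=C/[Zn]CC | intermediate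
12 | 14-membered carbocycle, (3S,4S,11S,12S,13S)-3,4:11,12-diepoxy-13-ol, E-C14=C1, E-C7=C8 | O[C@H]1/C=C/C[C@@H]2O[C@@]2(C)CC/C=C(C)/CC[C@@H]2O[C@]21C | intermediate
13 | propanoic anhydride | CCC(=O)OC(=O)CC | starting material
14 | (13S)-propanoate of 12 | CCC(=O)O[C@H]1/C=C/C[C@@H]2O[C@@]2(C)CC/C=C(C)/CC[C@@H]2O[C@]21C | intermediate
15 | (E)-O-trimethylsilyl ketene acetal of 14 | C/C=C(/O[Si](C)(C)C)O[C@H]1/C=C/C[C@@H]2O[C@@]2(C)CC/C=C(C)/CC[C@@H]2O[C@]21C | intermediate
16 | trimethylsilyl ester of 17 | C[Si](C)(C)OC(=O)[C@@H](C)[C@H]1C[C@@H]2O[C@@]2(C)CC/C=C(C)/CC[C@@H]2O[C@@]2(C)/C=C/1 | intermediate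
17 | (15S)-2-substituted propanoic acid on C1 of the (3S,4S,11S,12S)-diepoxy (7E,13E)-diene ring, C1 as in the target | OC(=O)[C@@H](C)[C@H]1C[C@@H]2O[C@@]2(C)CC/C=C(C)/CC[C@@H]2O[C@@]2(C)/C=C/1 | intermediate
18 | δ-lactone (3R,4S,11S,12S,15S; C1 as in the target), 4-OH, 11,12-epoxide, (7E,13E)-diene | C[C@@H]1C(=O)O[C@@H]2C[C@H]1/C=C/[C@]1(C)O[C@H]1CC/C(C)=C/CC[C@]2(C)O | intermediate
19 | δ-lactone (1R,3R,4S,11S,12S,15S), 4-OH, 11,12-epoxide, (7E)-olefin | C[C@@H]1C(=O)O[C@@H]2C[C@H]1CC[C@]1(C)O[C@H]1CC/C(C)=C/CC[C@]2(C)O | intermediate
20 | CNP0297487.4, (1R,3R,4S,6E,8S,11S,12S,15S)-8-hydroperoxide | C[C@@H]1C(=O)O[C@@H]2C[C@H]1CC[C@]1(C)O[C@H]1CC[C@](C)(OO)/C=C/C[C@]2(C)O | target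

Total step count: 11. Longest linear sequence: 11 steps (from 1).

## Least certain steps

**Step 9 (key step).**
- What may go wrong: the 11,12-epoxide may be lost once the acid is free. After the shift this epoxide is tertiary and allylic, so ionisation at C12 followed by capture at C14 by the carboxyl (five-membered ring) may compete with SN2 opening at C3. Endo opening at the tertiary C4 is a second leak.
- Fallback (from 14, rejoining at 19): the two events are decoupled and the allylic activation is removed before the acid is released. Enolisation as before, but silylation with t-BuMe2SiCl, should give after the same [3,3] shift the isolable tert-butyldimethylsilyl ester F1. Diimide under the conditions of step 10 should saturate C13=C14 to give the silyl ester F2. Bu4NF buffered with AcOH should free the saturated epoxy acid F3, which holds only ordinary trisubstituted epoxides and should lactonise to 19.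

**Step 7.**
- What may go wrong: oligomerisation or ethyl transfer may occur in place of ring closure. Facial control at C13 may erode if the epoxide oxygen binds zinc, or if ligand preference and substrate preference oppose each other.
- Fallback (from 8, rejoining at 12 and 14): Cp2Zr(H)Cl then I2 should give the (E)-vinyl iodide alcohol F4, and TEMPO/PhI(OAc)2 the iodo aldehyde F5. A Nozaki–Hiyama–Kishi closure (CrCl2, catalytic NiCl2, DMSO–THF, high dilution) should then give 12 together with its 13R epimer F6. Both epimers are usable: 12 goes through step 8, and F6 goes through Mitsunobu esterification with propanoic acid (inversion) to 14.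

**Step 2.**
- What may go wrong: the triflate may decompose through participation of the epoxide oxygen, or proton abstraction may outrun displacement at the epoxy-carbinyl carbon.
- Fallback (from 2, rejoining at 8): the C1–C2 bond is made by opening a terminal epoxide instead.
  - Lithium acetylide–ethylenediamine complex in DMSO should intercept the Payne-rearranged 2,3-epoxide at C2 to give the alkynyl (3R,4S)-diol F7.
  - Selective mesylation of the secondary hydroxyl gives the mesylate F8.
  - K2CO3/MeOH should close O4 onto C3 with inversion, restoring the (3S,4S)-epoxide as the terminal alkyne F9.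
  - The conditions of step 3 give its C13 alcohol F10, and those of step 4 give 8.

**Step 10.**
- What may go wrong: discrimination between the olefins may be insufficient, because C13=C14 is flanked by the quaternary C12 and the branched C1. This could lead to slow reduction and onset of attack at C7=C8.
- Fallback (from 18 to 19, no new compound): the olefins are told apart by coordination instead of by transition-state strain. Homogeneous hydrogenation with RhCl(PPh3)3 under H2 in benzene is used, a catalyst that binds 1,2-disubstituted but not trisubstituted olefins.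

**Step 11.**
- What may go wrong: hydrogen may be abstracted from C19 instead of C6, since both lie on the crowded side of the olefin, and attack may occur on the inner face.
- Fallback (from 19, returning to 19): a recycling loop replaces reliance on selectivity.
  - The regioisomeric (7S)-7-hydroperoxy-8(19)-ene F11 is separated.
  - PPh3 reduces it to the allylic alcohol F12.
  - Mitsunobu displacement with 2-nitrobenzenesulfonyl hydrazide should give the allylic diazene F13.
  - F13 loses N2 with transposition of the olefin back to C7=C8, regenerating 19 for renewed photooxygenation.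

## Further compounds

F1 | step 9 | tert-butyldimethylsilyl ester of 17 | CC(C)(C)[Si](C)(C)OC(=O)[C@@H](C)[C@H]1C[C@@H]2O[C@@]2(C)CC/C=C(C)/CC[C@@H]2O[C@@]2(C)/C=C/1
F2 | step 9 | 13,14-dihydro derivative of F1 | CC(C)(C)[Si](C)(C)OC(=O)[C@@H](C)[C@H]1C[C@@H]2O[C@@]2(C)CC/C=C(C)/CC[C@@H]2O[C@@]2(C)CC1
F3 | step 9 | 13,14-dihydro derivative of 17 | OC(=O)[C@@H](C)[C@H]1C[C@@H]2O[C@@]2(C)CC/C=C(C)/CC[C@@H]2O[C@@]2(C)CC1
F4 | step 7 | (E)-C14 vinyl iodide, bis-epoxy C13 alcohol | OC[C@]1(C)O[C@H]1CC/C(C)=C/CC[C@]2(C)O[C@H]2C/C=C/I
F5 | step 7 | (E)-C14 vinyl iodide, bis-epoxy C13 aldehyde | O=C[C@]1(C)O[C@H]1CC/C(C)=C/CC[C@]2(C)O[C@H]2C/C=C/I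
F6 | step 7 | 13R epimer of 12 | O[C@@H]1/C=C/C[C@@H]2O[C@@]2(C)CC/C=C(C)/CC[C@@H]2O[C@]21C
F7 | step 2 | alkynyl (3R,4S)-diol | C#CC[C@@H](O)[C@@](C)(O)CC/C=C(C)/CCC=C(C)C
F8 | step 2 | C3 mesylate of F7 | C#CC[C@@H](OS(C)(=O)=O)[C@@](C)(O)CC/C=C(C)/CCC=C(C)C
F9 | step 2 | (3S,4S)-epoxy dienyne with terminal alkyne | CC(C)=CCC/C(C)=C/CC[C@]1(C)O[C@H]1CC#C
F10 | step 2 | C13 allylic alcohol of F9 | OC/C(C)=C/CC/C(C)=C/CC[C@]1(C)O[C@H]1CC#C
F0 | step 10 | none | none
F11 | step 11 | (7S)-7-hydroperoxy-8(19)-ene regioisomer of 20 | C[C@@H]1C(=O)O[C@@H]2C[C@H]1CC[C@]1(C)O[C@H]1CCC(=C)[C@@H](OO)CC[C@]2(C)O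
F12 | step 11 | (7S)-7-hydroxy-8(19)-ene | C[C@@H]1C(=O)O[C@@H]2C[C@H]1CC[C@]1(C)O[C@H]1CCC(=C)[C@@H](O)CC[C@]2(C)O
F13 | step 11 | C7 allylic diazene (inverted at C7) | C[C@@H]1C(=O)O[C@@H]2C[C@H]1CC[C@]1(C)O[C@H]1CCC(=C)[C@H](N=N)CC[C@]2(C)O
A1 | alternative 1 | macrocyclic (3E,7E,11E)-triene acid, C1 and C15 as in the target | C[C@H](C(=O)O)[C@H]1C/C=C(C)/CC/C=C(C)/CC/C=C(C)/CC1
A2 | alternative 2 | C3 aldehyde / C4 methyl ketone seco ester with 11,12-epoxide | COC(=O)[C@@H](C)[C@@H](CC=O)CC[C@]1(C)O[C@H]1CC/C(C)=C/CCC(C)=O
A3 | alternative 3 | macrocyclic (3R,4S)-diol with C1=C14 olefin and 11,12-epoxide | O[C@@H]1C/C=C/C[C@]2(C)O[C@H]2CC/C(C)=C/CC[C@]1(C)O
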